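**Retrosynthetic overview**

- The target, 5,7,3',5'-tetrahydroxy-6,8,4'-trimethoxyflavone, is unmasked last from a flavone carrying benzyl ethers on O5 and O7 and methoxymethyl (MOM) ethers on O3' and O5'.
- Key disconnection at C2–C1': C2 is the beta carbon of the O1–C2=C3–C4=O enone of ring C, and ring B is symmetric about its C1'–C4' axis, with C1' the one C–H of a 2-methoxyresorcinol diether that has no ortho substituent. The halves are therefore a 2-unsubstituted chromone and an arylboronic acid, joined by oxidative boron Heck arylation.
- Ring B half: 2-methoxyresorcinol, MOM protection, sterically governed C–H borylation at C5, cleavage of the pinacol boronate.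
- Ring A/C half: syringol supplies O7 flanked by the C6 and C8 methoxy groups; dibromination and double hydroxylation add O5 and O1; Hoesch acetylation fills the last ring carbon (C4a); ring C is closed through the enaminone.
- Ring order: rings A and B are bought as benzenes; ring C (the pyranone) is the only ring formed, before the coupling. There are no stereocenters.

Key step: step 9

Remark: positions are given in flavone numbering (O1, C2–C4, ring A C4a–C8a, ring B C1'–C6'); the target is achiral, so no configuration has to be set.

**Route**

Step 1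
Reactants: 1 syringol (2,6-dimethoxyphenol); 2 benzyl bromide
Product: 3 2-(benzyloxy)-1,3-dimethoxybenzene
Conditions: K2CO3, acetone, reflux
Reagents that add atoms: none
Why: Williamson ether synthesis: the phenoxide of the only hydroxyl group displaces bromide from benzyl bromide, and the benzyl ether then shields the future O7 through all ring A chemistry.

Step 2
Reactants: 3 2-(benzyloxy)-1,3-dimethoxybenzene
Product: 4 3-(benzyloxy)-1,5-dibromo-2,4-dimethoxybenzene
Conditions: NBS (2.1 equiv), MeCN, 0 °C to rt, dark
Reagents that add atoms: N-bromosuccinimide, O=C1CCC(=O)N1Br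
Why: Electrophilic aromatic bromination: C4 and C6 of 3 are each ortho to one methoxy group and para to the other, whereas C5 is meta to both and para only to the central benzyloxy group, which is twisted out of conjugation, so the two bromines should enter at C4 and C6.

Step 3
Reactants: 4 3-(benzyloxy)-1,5-dibromo-2,4-dimethoxybenzene
Product: 5 5-(benzyloxy)-4,6-dimethoxybenzene-1,3-diol
Conditions: Pd2(dba)3 (4 mol%), tBuXPhos (16 mol%), KOH (6 equiv), 1,4-dioxane/H2O (1:1), 100 °C, argon; then aq. HCl to pH 3
Reagents that add atoms: potassium hydroxide, [K+].[OH-]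
Why: Palladium-catalysed hydroxylation of aryl bromides (C–O cross-coupling with hydroxide): the bulky biaryl di-tert-butylphosphine speeds reductive elimination from the aryl–palladium hydroxide and holds back diaryl ether formation, each bromide has only one ortho substituent, and benzyl and methyl ethers are inert to hot aqueous KOH.

Step 4
Reactants: 5 5-(benzyloxy)-4,6-dimethoxybenzene-1,3-diol
Product: 7 1-[4-(benzyloxy)-2,6-dihydroxy-3,5-dimethoxyphenyl]ethan-1-one, via ketiminium chloride 6 (not isolated)
Conditions: MeCN (3 equiv), ZnCl2, HCl (g), Et2O, 0 °C; then H2O, 100 °C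
Reagents that add atoms: acetonitrile, CC#N; water, O
Why: Houben–Hoesch acylation: the nitrilium-type electrophile formed from acetonitrile, HCl and ZnCl2 attacks the single unsubstituted ring carbon of 5, which lies ortho to both hydroxyl groups on a ring activated by five oxygen substituents, and hydrolysis of the precipitated ketiminium salt gives the ketone under conditions (0 °C, no strong Lewis acid) that should spare the benzyl ether.

Step 5
Reactants: 7 1-[4-(benzyloxy)-2,6-dihydroxy-3,5-dimethoxyphenyl]ethan-1-one
Product: 9 7-(benzyloxy)-5-hydroxy-6,8-dimethoxy-4H-chromen-4-one, via enaminone 8 (not isolated)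
Conditions: Me2NCH(OMe)2 (2.5 equiv), toluene, 95 °C; evaporate; then 2 M aq. HCl, THF, 50 °C
Reagents that add atoms: N,N-dimethylformamide dimethyl acetal, COC(OC)N(C)C
Why: Enaminone route to 2-unsubstituted chromones: condensation of the methyl ketone with the amide acetal gives the enaminone, under acid an ortho hydroxyl adds to its beta carbon and dimethylamine is expelled (6-endo addition–elimination forming the O1–C2 bond), and because the two ortho hydroxyls are equivalent only one chromone can form.

Step 6
Reactants: 9 7-(benzyloxy)-5-hydroxy-6,8-dimethoxy-4H-chromen-4-one; 2 benzyl bromide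
Product: 10 5,7-bis(benzyloxy)-6,8-dimethoxy-4H-chromen-4-one
Conditions: K2CO3, Bu4NI (10 mol%), DMF, 60 °C
Reagents that add atoms: none
Why: Williamson ether synthesis: the 5-hydroxyl is hydrogen-bonded to the C4 carbonyl and flanked by the C6 methoxy group, hence the polar solvent, iodide catalysis and heating, while anhydrous carbonate spares the base-sensitive C2 of the chromone.

Step 7
Reactants: 11 2-methoxyresorcinol (2-methoxybenzene-1,3-diol)
Product: 12 2-methoxy-1,3-bis(methoxymethoxy)benzene
Conditions: NaH (2.4 equiv), MOMCl (2.4 equiv), DMF, 0 °C to rt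
Reagents that add atoms: chloromethyl methyl ether, COCCl
Why: Williamson-type O-alkylation of both phenoxides by the reactive alpha-chloro ether gives the bis-MOM acetal, a protecting group without aromatic C–H bonds that could compete in the borylation.

Step 8
Reactants: 12 2-methoxy-1,3-bis(methoxymethoxy)benzene; 13 bis(pinacolato)diboron
Product: 15 [4-methoxy-3,5-bis(methoxymethoxy)phenyl]boronic acid, via pinacol boronate 14 (not isolated)
Conditions: [Ir(OMe)(cod)]2 (1.5 mol%), 4,4'-di-tert-butyl-2,2'-bipyridine (3 mol%), B2pin2 (1.0 equiv), THF, 80 °C; evaporate; then NaIO4 (3 equiv), NH4OAc (3 equiv), acetone/H2O (1:1), rt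
Reagents that add atoms: water, O
Why: Iridium-catalysed aromatic C–H borylation is governed by sterics, so of the three ring hydrogens only the one at C5, which has no ortho substituent, should react; oxidative cleavage of the pinacol unit by NaIO4 in ammonium acetate buffer then frees the boronic acid without touching the acid-sensitive MOM acetals.

Step 9
Reactants: 10 5,7-bis(benzyloxy)-6,8-dimethoxy-4H-chromen-4-one; 15 [4-methoxy-3,5-bis(methoxymethoxy)phenyl]boronic acid
Product: 16 5,7-bis(benzyloxy)-6,8-dimethoxy-2-[4-methoxy-3,5-bis(methoxymethoxy)phenyl]-4H-chromen-4-one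
Conditions: Pd(OCOCF3)2 (10 mol%), DDQ (1.5 equiv), 1,4-dioxane/DMSO (9:1), 60 °C; 15 (2 equiv) added in portions
Reagents that add atoms: none
Why: Transmetalation of the arylboronic acid to divalent palladium gives an aryl–palladium trifluoroacetate that adds syn across C2=C3 of the chromone, the aryl group going to the electrophilic C2 and palladium to C3, which forms the C2–C1' bond. The carbon-bound palladium enolate equilibrates through its oxygen-bound form, which brings palladium syn to the C2 hydrogen, so beta-hydride elimination restores the C2=C3 double bond and DDQ returns zerovalent palladium to the divalent state. This is an oxidative boron Heck (oxidative Heck-type) arylation, a known reaction of chromones with arylboronic acids; no ring is closed and no stereocenter is created. The step needs arylation at C2 rather than C3 and cross-coupling rather than biaryl homocoupling: the first follows from the polarity of the enone, because migratory insertion places carbon at the beta position, and the second is helped by portionwise addition of an excess of the boronic acid. The boronic acid has no ortho substituents, so transmetalation should be fast, and the benzyl and MOM ethers should tolerate the base-free, only weakly acidic medium.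

Step 10
Reactants: 16 5,7-bis(benzyloxy)-6,8-dimethoxy-2-[4-methoxy-3,5-bis(methoxymethoxy)phenyl]-4H-chromen-4-one
Product: 17 5,7-dihydroxy-6,8-dimethoxy-2-[4-methoxy-3,5-bis(methoxymethoxy)phenyl]-4H-chromen-4-one
Conditions: H2 (1 atm), 10% Pd/C, THF/MeOH (1:1), rt
Reagents that add atoms: none
Why: Catalytic hydrogenolysis of benzyl aryl ethers over palladium on carbon: the benzylic C–O bonds are cleaved at 1 atm and room temperature, while the MOM acetals, the methyl ethers and the C2=C3 bond of the conjugated pyranone should not be reduced under these conditions.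

Step 11
Reactants: 17 5,7-dihydroxy-6,8-dimethoxy-2-[4-methoxy-3,5-bis(methoxymethoxy)phenyl]-4H-chromen-4-one
Product: 18 5,7-dihydroxy-2-(3,5-dihydroxy-4-methoxyphenyl)-6,8-dimethoxy-4H-chromen-4-one (CNP0185233.0)
Conditions: 3 M HCl, MeOH/THF, 50 °C
Reagents that add atoms: none
Why: Acid-catalysed acetal methanolysis (MOM removal): protonation of the acetal and transfer of the methoxymethyl group to methanol frees both ring B phenols, methyl aryl ethers are stable to dilute HCl, and because ring A carries the same substituents on either side of C7 an acid-induced opening and reclosure of ring C could only return the same flavone.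

**Compound list**

1 | syringol (2,6-dimethoxyphenol) | COc1cccc(OC)c1O | starting material
2 | benzyl bromide | BrCc1ccccc1 | starting material
3 | 2-(benzyloxy)-1,3-dimethoxybenzene | COc1cccc(OC)c1OCc1ccccc1 | intermediate
4 | 3-(benzyloxy)-1,5-dibromo-2,4-dimethoxybenzene | COc1c(Br)cc(Br)c(OC)c1OCc1ccccc1 | intermediate
5 | 5-(benzyloxy)-4,6-dimethoxybenzene-1,3-diol | COc1c(O)cc(O)c(OC)c1OCc1ccccc1 | intermediate
6 | 1-[4-(benzyloxy)-2,6-dihydroxy-3,5-dimethoxyphenyl]ethan-1-iminium chloride | CC(=[NH2+])c1c(O)c(OC)c(OCc2ccccc2)c(OC)c1O.[Cl-] | intermediate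
7 | 1-[4-(benzyloxy)-2,6-dihydroxy-3,5-dimethoxyphenyl]ethan-1-one | CC(=O)c1c(O)c(OC)c(OCc2ccccc2)c(OC)c1O | intermediate
8 | (E)-1-[4-(benzyloxy)-2,6-dihydroxy-3,5-dimethoxyphenyl]-3-(dimethylamino)prop-2-en-1-one | CN(C)/C=C/C(=O)c1c(O)c(OC)c(OCc2ccccc2)c(OC)c1O | intermediate
9 | 7-(benzyloxy)-5-hydroxy-6,8-dimethoxy-4H-chromen-4-one | COc1c(OCc2ccccc2)c(OC)c2occc(=O)c2c1O | intermediate
10 | 5,7-bis(benzyloxy)-6,8-dimethoxy-4H-chromen-4-one | COc1c(OCc2ccccc2)c(OC)c2occc(=O)c2c1OCc1ccccc1 | intermediate
11 | 2-methoxyresorcinol (2-methoxybenzene-1,3-diol) | COc1c(O)cccc1O | starting material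
12 | 2-methoxy-1,3-bis(methoxymethoxy)benzene | COCOc1cccc(OCOC)c1OC | intermediate
13 | bis(pinacolato)diboron | CC1(C)OB(OC1(C)C)B1OC(C)(C)C(C)(C)O1 | starting material
14 | 2-[4-methoxy-3,5-bis(methoxymethoxy)phenyl]-4,4,5,5-tetramethyl-1,3,2-dioxaborolane | COCOc1cc(B2OC(C)(C)C(C)(C)O2)cc(OCOC)c1OC | intermediate
15 | [4-methoxy-3,5-bis(methoxymethoxy)phenyl]boronic acid | COCOc1cc(B(O)O)cc(OCOC)c1OC | intermediate
16 | 5,7-bis(benzyloxy)-6,8-dimethoxy-2-[4-methoxy-3,5-bis(methoxymethoxy)phenyl]-4H-chromen-4-one | COCOc1cc(-c2cc(=O)c3c(OCc4ccccc4)c(OC)c(OCc4ccccc4)c(OC)c3o2)cc(OCOC)c1OC | intermediate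
17 | 5,7-dihydroxy-6,8-dimethoxy-2-[4-methoxy-3,5-bis(methoxymethoxy)phenyl]-4H-chromen-4-one | COCOc1cc(-c2cc(=O)c3c(O)c(OC)c(O)c(OC)c3o2)cc(OCOC)c1OC | intermediate
18 | 5,7-dihydroxy-2-(3,5-dihydroxy-4-methoxyphenyl)-6,8-dimethoxy-4H-chromen-4-one (CNP0185233.0) | COc1c(O)cc(-c2cc(=O)c3c(O)c(OC)c(O)c(OC)c3o2)cc1O | target

**Step count**

Total step count: 11. Longest linear sequence: 9 steps (steps 1–6, then 9–11); the ring B branch (steps 7–8) joins at step 9.

**Steps most likely to fail**

Step 9 (key coupling). The palladium enolate may be protonated before beta-hydride elimination, stopping at the saturated ketone. The electron-rich boronic acid may also be lost to oxidative homocoupling or protodeboronation in the presence of DDQ. The fallback separates bond formation from oxidation. Chromone 10 and boronic acid 15 would be joined by redox-neutral conjugate addition under bipyridine-ligated cationic divalent palladium (Pd(OCOCF3)2, 2,2'-bipyridine, NH4PF6, H2O, ClCH2CH2Cl, 60 °C), where protonation of the enolate is the wanted outcome. This would give racemic 5,7-bis(benzyloxy)-6,8-dimethoxy-2-[4-methoxy-3,5-bis(methoxymethoxy)phenyl]chroman-4-one F1. Its C2 stereocenter is of no consequence, because dehydrogenation with DDQ in 1,4-dioxane at reflux, with no boronic acid or palladium present, would remove it and give flavone 16, where the route is rejoined.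

Step 4 (Hoesch acetylation). The crowded central benzyl ether may be cleaved by HCl/ZnCl2, or the reaction may stall at O-bound imidates. The fallback replaces electrophilic acylation by directed ortho-metalation. Diol 5 would be protected (NaH, MOMCl, DMF) as 3-(benzyloxy)-2,4-dimethoxy-1,5-bis(methoxymethoxy)benzene F2. The ring C–H between the two MOM ethers would be lithiated (n-BuLi, THF, 0 °C) and acylated with N-methoxy-N-methylacetamide at −78 °C to give 1-[4-(benzyloxy)-3,5-dimethoxy-2,6-bis(methoxymethoxy)phenyl]ethan-1-one F3. Mild acid methanolysis (2 M HCl, MeOH, 40 °C) would then free the two phenols and return the route to acetophenone 7.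

Step 3 (double hydroxylation). The second C–O coupling may be incomplete, hydrodebromination may compete, and the electron-rich resorcinolate may degrade oxidatively in hot KOH. The fallback replaces C–O coupling by C–B coupling followed by boron-to-oxygen migration. Dibromide 4 would undergo double Miyaura borylation (Pd(dppf)Cl2, bis(pinacolato)diboron 13, KOAc, 1,4-dioxane, 90 °C) to 2,2'-[5-(benzyloxy)-4,6-dimethoxy-1,3-phenylene]bis(4,4,5,5-tetramethyl-1,3,2-dioxaborolane) F4. Oxidation with H2O2/NaOH in THF at 0 °C would deliver diol 5, where the route is rejoined.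

Further compounds
F1 | step 9 | 5,7-bis(benzyloxy)-6,8-dimethoxy-2-[4-methoxy-3,5-bis(methoxymethoxy)phenyl]chroman-4-one (racemic) | COCOc1cc(C2CC(=O)c3c(OCc4ccccc4)c(OC)c(OCc4ccccc4)c(OC)c3O2)cc(OCOC)c1OC
F2 | step 4 | 3-(benzyloxy)-2,4-dimethoxy-1,5-bis(methoxymethoxy)benzene | COCOc1cc(OCOC)c(OC)c(OCc2ccccc2)c1OC
F3 | step 4 | 1-[4-(benzyloxy)-3,5-dimethoxy-2,6-bis(methoxymethoxy)phenyl]ethan-1-one | CC(=O)c1c(OCOC)c(OC)c(OCc2ccccc2)c(OC)c1OCOC
F4 | step 3 | 2,2'-[5-(benzyloxy)-4,6-dimethoxy-1,3-phenylene]bis(4,4,5,5-tetramethyl-1,3,2-dioxaborolane) | COc1c(B2OC(C)(C)C(C)(C)O2)cc(B2OC(C)(C)C(C)(C)O2)c(OC)c1OCc1ccccc1
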